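The route rests on disconnecting the C3a–C4 bond of the furofuran, the bond between the acetoxy-bearing bridgehead and the neighbouring benzylic carbon. A Norrish–Yang photocyclization forms it: the excited carbonyl of an oxolan-3-one (the future C3a) abstracts a benzylic hydrogen from the arylmethyl ether on its α-substituent, and the resulting 1,5-biradical closes the second oxolane ring, creating the tertiary alcohol at C3a and the C4 stereocentre in one operation. The precursor is a trans-4,5-disubstituted oxolan-3-one whose two stereocentres (future C6a and C1) come from one iridium-catalysed anti-(hydroxymethyl)allylation. Both aryl groups derive from the same O-benzylvanillyl alcohol. Acetylation and hydrogenolysis finish the synthesis.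

Key step: step 7

Numbering: the target is numbered as 1H,3H-furo[3,4-c]furan (C1, O2, C3, C3a, C4, O5, C6, C6a). Ring 1 is C1–O2–C3–C3a–C6a and ring 2 is C3a–C4–O5–C6–C6a.
Assumption: (R)-SEGPHOS is taken as the ligand enantiomer that delivers the (1R,2S)-diol 5; if the sense of induction proves opposite, (S)-SEGPHOS is used and nothing else changes.

Step 1
Reactants: 1 [4-(benzyloxy)-3-methoxyphenyl]methanol
Product: 2 1-(benzyloxy)-4-(bromomethyl)-2-methoxybenzene
Conditions: PBr3 (0.4 equiv), Et2O, 0 °C
Reagents that add atoms: phosphorus tribromide, BrP(Br)Br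
Why: The alcohol is activated as a phosphite ester and displaced by bromide (SN2 at a primary benzylic carbon), and the aryl ethers are inert at 0 °C.

Step 2
Reactants: 1 [4-(benzyloxy)-3-methoxyphenyl]methanol; 3 4-ethenyl-1,3-dioxolan-2-one (racemic)
Product: 5 (1R,2S)-1-[4-(benzyloxy)-3-methoxyphenyl]-2-ethenylpropane-1,3-diol, via aldehyde 4 (not isolated)
Conditions: [Ir(cod)Cl]2 (2.5 mol %), (R)-SEGPHOS (5 mol %), 4-cyano-3-nitrobenzoic acid (10 mol %), K3PO4 (cat.), 3 (2 equiv), THF, 90 °C, sealed tube
Reagents that add atoms: none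
Why: In this iridium-catalysed transfer-hydrogenative carbonyl (hydroxymethyl)allylation, 1 is dehydrogenated to aldehyde 4 and ionisation with decarboxylation of 3 gives a (hydroxymethyl)allyl–iridium species whose (E)-σ-allyl form adds through a closed chair-like transition state, so the anti relationship of C1 and C2 follows from the allyl geometry and the absolute configuration from the chiral bisphosphine.

Step 3
Reactants: 5 (1R,2S)-1-[4-(benzyloxy)-3-methoxyphenyl]-2-ethenylpropane-1,3-diol; 2 1-(benzyloxy)-4-(bromomethyl)-2-methoxybenzene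
Product: 6 (1R,2S)-1-[4-(benzyloxy)-3-methoxyphenyl]-2-({[4-(benzyloxy)-3-methoxyphenyl]methoxy}methyl)but-3-en-1-ol
Conditions: Ag2O (1.5 equiv), 2 (1.1 equiv), CH2Cl2, rt, dark
Reagents that add atoms: none
Why: Ag2O-mediated Williamson etherification should alkylate the less hindered primary hydroxyl of the 1,3-diol with the activated benzylic bromide and leave the secondary benzylic hydroxyl free; no stereocentre is touched.

Step 4
Reactants: 6 (1R,2S)-1-[4-(benzyloxy)-3-methoxyphenyl]-2-({[4-(benzyloxy)-3-methoxyphenyl]methoxy}methyl)but-3-en-1-ol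
Product: 7 (1R,2S,3RS)-1-[4-(benzyloxy)-3-methoxyphenyl]-2-({[4-(benzyloxy)-3-methoxyphenyl]methoxy}methyl)butane-1,3,4-triol
Conditions: OsO4 (2 mol %), NMO (1.5 equiv), acetone/H2O 4:1, rt
Reagents that add atoms: osmium tetroxide (catalytic oxygen carrier), O=[Os](=O)(=O)=O; N-methylmorpholine N-oxide, C[N+]1([O-])CCOCC1; water, O
Why: Catalytic syn-dihydroxylation of the only alkene (OsO4 with NMO as terminal oxidant) gives the new carbinol centre as a mixture, which is irrelevant because that carbon becomes the ketone in step 6.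

Step 5
Reactants: 7 (1R,2S,3RS)-1-[4-(benzyloxy)-3-methoxyphenyl]-2-({[4-(benzyloxy)-3-methoxyphenyl]methoxy}methyl)butane-1,3,4-triol
Product: 9 (3RS,4R,5R)-5-[4-(benzyloxy)-3-methoxyphenyl]-4-({[4-(benzyloxy)-3-methoxyphenyl]methoxy}methyl)oxolan-3-ol, via primary tosylate 8 (not isolated)
Conditions: TsCl (1.05 equiv), pyridine, CH2Cl2, 0 °C to rt; then 60 °C
Reagents that add atoms: none
Why: Selective sulfonylation of the primary hydroxyl followed by intramolecular Williamson etherification (5-exo-tet) by the benzylic hydroxyl closes ring 1 without breaking a bond to either stereocentre, so the anti diol becomes the trans-4,5-disubstituted oxolane.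

Step 6
Reactants: 9 (3RS,4R,5R)-5-[4-(benzyloxy)-3-methoxyphenyl]-4-({[4-(benzyloxy)-3-methoxyphenyl]methoxy}methyl)oxolan-3-ol
Product: 10 (4S,5R)-5-[4-(benzyloxy)-3-methoxyphenyl]-4-({[4-(benzyloxy)-3-methoxyphenyl]methoxy}methyl)oxolan-3-one
Conditions: Dess–Martin periodinane (1.3 equiv), NaHCO3, CH2Cl2, 0 °C to rt
Reagents that add atoms: none
Why: Dess–Martin oxidation under buffered, non-basic conditions converges both C3 epimers to one ketone and avoids β-elimination of the two β-alkoxy groups, the α-stereocentre C4 being already in its more stable trans arrangement.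

Step 7
Reactants: 10 (4S,5R)-5-[4-(benzyloxy)-3-methoxyphenyl]-4-({[4-(benzyloxy)-3-methoxyphenyl]methoxy}methyl)oxolan-3-one
Product: 12 (1R,3aR,4S,6aS)-1,4-bis[4-(benzyloxy)-3-methoxyphenyl]tetrahydro-1H,3H-furo[3,4-c]furan-3a-ol, via 1,5-biradical 11 (not isolated)
Conditions: hν (medium-pressure Hg lamp, borosilicate filter, λ > 300 nm), degassed benzene (0.01 M), rt
Reagents that add atoms: none
Why: n→π* excitation of the ring ketone (C3 of 10, the future C3a) is followed by 1,6-hydrogen transfer through a seven-membered transition state from the benzylic OCH2Ar group, the only abstractable site because the γ-position is the ether oxygen, to give 1,5-biradical 11, whose two radical centres combine to form the C3a–C4 bond. The closest known reaction is the Norrish–Yang photocyclization of β-alkoxy ketones by δ-hydrogen abstraction to 3-hydroxyoxolanes. Ring 2 (C3a, C4, O5, C6, C6a) is closed by radical–radical recombination of the 1,5-biradical, formally a 5-exo attack of the benzylic carbon on the carbonyl carbon. C3a is controlled by the tether: the benzylic radical hangs from C6a (C4 of 10) and can reach only the same face of the ketyl carbon, which enforces the cis ring fusion and places the hydroxyl on the convex face; C4 is controlled by the bicyclic transition state, in which the aryl group of the freely rotating benzylic radical takes the exo (convex) position. The step needs site selectivity of hydrogen abstraction, secured by geometry (the C5–H of 10 is β to the carbonyl and the O-benzyl CH2 groups are remote), and it must outrun α-cleavage of the oxolanone, which the activated benzylic ether C–H bond and the filter that leaves the arenes unexcited should favour.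

Step 8
Reactants: 12 (1R,3aR,4S,6aS)-1,4-bis[4-(benzyloxy)-3-methoxyphenyl]tetrahydro-1H,3H-furo[3,4-c]furan-3a-ol
Product: 13 (1R,3aR,4S,6aS)-1,4-bis[4-(benzyloxy)-3-methoxyphenyl]tetrahydro-1H,3H-furo[3,4-c]furan-3a-yl acetate
Conditions: Ac2O (5 equiv), DMAP (1 equiv), Et3N, CH2Cl2, rt to 40 °C
Reagents that add atoms: acetic anhydride, CC(=O)OC(C)=O
Why: DMAP-catalysed acyl transfer through the N-acetylpyridinium ion should acetylate the hindered tertiary bridgehead alcohol, which sits on the convex face and is the only free hydroxyl.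

Step 9
Reactants: 13 (1R,3aR,4S,6aS)-1,4-bis[4-(benzyloxy)-3-methoxyphenyl]tetrahydro-1H,3H-furo[3,4-c]furan-3a-yl acetate
Product: 14 (1R,3aR,4S,6aS)-1,4-bis(4-hydroxy-3-methoxyphenyl)tetrahydro-1H,3H-furo[3,4-c]furan-3a-yl acetate
Conditions: H2 (1 atm), 10% Pd/C, EtOAc, rt, stopped at consumption of 13
Reagents that add atoms: none
Why: Hydrogenolysis of the two aryl benzyl ethers over Pd/C is much faster than cleavage of the dialkyl benzylic C–O bonds of the furofuran or of the acetate, so the diphenol should be obtained with all four stereocentres untouched.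

Compound list
1 | [4-(benzyloxy)-3-methoxyphenyl]methanol | COc1cc(CO)ccc1OCc1ccccc1 | starting material
2 | 1-(benzyloxy)-4-(bromomethyl)-2-methoxybenzene | COc1cc(CBr)ccc1OCc1ccccc1 | intermediate
3 | 4-ethenyl-1,3-dioxolan-2-one (racemic) | C=CC1COC(=O)O1 | starting material
4 | 4-(benzyloxy)-3-methoxybenzaldehyde | COc1cc(C=O)ccc1OCc1ccccc1 | intermediate
5 | (1R,2S)-1-[4-(benzyloxy)-3-methoxyphenyl]-2-ethenylpropane-1,3-diol | COc1cc([C@H](O)[C@H](CO)C=C)ccc1OCc1ccccc1 | intermediate
6 | (1R,2S)-1-[4-(benzyloxy)-3-methoxyphenyl]-2-({[4-(benzyloxy)-3-methoxyphenyl]methoxy}methyl)but-3-en-1-ol | COc1cc([C@H](O)[C@H](COCc2ccc(OCc3ccccc3)c(OC)c2)C=C)ccc1OCc1ccccc1 | intermediate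
7 | (1R,2S,3RS)-1-[4-(benzyloxy)-3-methoxyphenyl]-2-({[4-(benzyloxy)-3-methoxyphenyl]methoxy}methyl)butane-1,3,4-triol | COc1cc([C@H](O)[C@H](COCc2ccc(OCc3ccccc3)c(OC)c2)C(O)CO)ccc1OCc1ccccc1 | intermediate
8 | (2RS,3S,4R)-4-[4-(benzyloxy)-3-methoxyphenyl]-3-({[4-(benzyloxy)-3-methoxyphenyl]methoxy}methyl)-2,4-dihydroxybutyl 4-methylbenzenesulfonate | COc1cc([C@H](O)[C@H](COCc2ccc(OCc3ccccc3)c(OC)c2)C(O)COS(=O)(=O)c2ccc(C)cc2)ccc1OCc1ccccc1 | intermediate
9 | (3RS,4R,5R)-5-[4-(benzyloxy)-3-methoxyphenyl]-4-({[4-(benzyloxy)-3-methoxyphenyl]methoxy}methyl)oxolan-3-ol | COc1cc([C@@H]2OCC(O)[C@H]2COCc2ccc(OCc3ccccc3)c(OC)c2)ccc1OCc1ccccc1 | intermediate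
10 | (4S,5R)-5-[4-(benzyloxy)-3-methoxyphenyl]-4-({[4-(benzyloxy)-3-methoxyphenyl]methoxy}methyl)oxolan-3-one | COc1cc([C@@H]2OCC(=O)[C@H]2COCc2ccc(OCc3ccccc3)c(OC)c2)ccc1OCc1ccccc1 | intermediate
11 | 1,5-biradical of 10 (ketyl carbon C3 and benzylic ether carbon) | COc1cc([C@@H]2OC[C](O)[C@H]2CO[CH]c2ccc(OCc3ccccc3)c(OC)c2)ccc1OCc1ccccc1 | intermediate
12 | (1R,3aR,4S,6aS)-1,4-bis[4-(benzyloxy)-3-methoxyphenyl]tetrahydro-1H,3H-furo[3,4-c]furan-3a-ol | COc1cc([C@@H]2OC[C@@]3(O)[C@H](c4ccc(OCc5ccccc5)c(OC)c4)OC[C@@H]23)ccc1OCc1ccccc1 | intermediate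
13 | (1R,3aR,4S,6aS)-1,4-bis[4-(benzyloxy)-3-methoxyphenyl]tetrahydro-1H,3H-furo[3,4-c]furan-3a-yl acetate | COc1cc([C@@H]2OC[C@@]3(OC(C)=O)[C@H](c4ccc(OCc5ccccc5)c(OC)c4)OC[C@@H]23)ccc1OCc1ccccc1 | intermediate
14 | (1R,3aR,4S,6aS)-1,4-bis(4-hydroxy-3-methoxyphenyl)tetrahydro-1H,3H-furo[3,4-c]furan-3a-yl acetate | COc1cc([C@@H]2OC[C@@]3(OC(C)=O)[C@H](c4ccc(O)c(OC)c4)OC[C@@H]23)ccc1O | target

Total step count: 9
Longest linear sequence: 8 steps (steps 2 to 9 from 1; the branch through bromide 2, steps 1 and 3 to 9, is equally long)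

Steps most likely to fail

Step 7. The excited oxolanone may undergo α-cleavage, may be quenched by the electron-rich arenes before hydrogen transfer, or the biradical may close with the aryl group on the concave face. The fallback sets out from 10 and comes back at 12, and builds the same bond by olefination instead of photochemistry. Bromide 2 and PPh3 (toluene, 80 °C) give [4-(benzyloxy)-3-methoxybenzyl]triphenylphosphonium bromide F1. Its ylide (KN(SiMe3)2, THF, −78 °C to rt) should olefinate 10 to (4S,5R)-5-[4-(benzyloxy)-3-methoxyphenyl]-4-({[4-(benzyloxy)-3-methoxyphenyl]methoxy}methyl)-3-{[4-(benzyloxy)-3-methoxyphenyl]methylidene}oxolane F2, for which an E/Z mixture is acceptable. OsO4/NMO dihydroxylation should occur on the ring face opposite to the C4 side chain and give (3R,4S,5R)-5-[4-(benzyloxy)-3-methoxyphenyl]-4-({[4-(benzyloxy)-3-methoxyphenyl]methoxy}methyl)-3-{[4-(benzyloxy)-3-methoxyphenyl](hydroxy)methyl}oxolan-3-ol F3, with the tertiary hydroxyl already in the configuration of 12. Catalytic camphorsulfonic acid (CH2Cl2, 0 °C) should then ionise the electron-rich secondary benzylic alcohol. The side-chain ether oxygen captures the cation in a five-membered closure with the aryl group on the convex face, and the arylmethyl group leaves and is returned as alcohol 1 (debenzylative cycloetherification), giving 12.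

Step 5. The vicinal secondary hydroxyl may close onto the primary sulfonate to give an epoxide, the side-chain ether oxygen may take part in the displacement, or the primary hydroxyl may not be sulfonylated cleanly in the presence of two secondary ones. The fallback sets out from 7 and comes back at 9, and closes ring 1 at the other C–O bond. Catalytic camphorsulfonic acid (or BF3·OEt2 at −40 °C) in CH2Cl2 ionises the p-alkoxybenzylic alcohol and the primary hydroxyl traps the cation (5-exo). Under reversible ionisation the aryl group should settle trans to the C4 substituent, so C5 is then set by C4 instead of being inherited from step 2. This fallback makes no compound outside the list (F0).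

Step 9. Hydrogenation may not stop after O-debenzylation and may open the benzylic C–O bonds of the furofuran (C1–O2, C4–O5). The fallback sets out from 13 and comes back at 14 without any reductant. BCl3 in CH2Cl2 at −78 °C with excess pentamethylbenzene as a non-basic benzyl cation scavenger cleaves the aryl benzyl ethers by Lewis-acid-assisted heterolysis. A quench at −78 °C with MeOH should limit epimerisation of the benzylic ether centres and spare the acetate. This fallback makes no compound outside the list (F0).

Further compounds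
F1 | step 7 | [4-(benzyloxy)-3-methoxybenzyl]triphenylphosphonium bromide | COc1cc(C[P+](c2ccccc2)(c2ccccc2)c2ccccc2)ccc1OCc1ccccc1.[Br-]
F2 | step 7 | (4S,5R)-5-[4-(benzyloxy)-3-methoxyphenyl]-4-({[4-(benzyloxy)-3-methoxyphenyl]methoxy}methyl)-3-{[4-(benzyloxy)-3-methoxyphenyl]methylidene}oxolane (E/Z mixture) | COc1cc([C@@H]2OCC(=Cc3ccc(OCc4ccccc4)c(OC)c3)[C@H]2COCc2ccc(OCc3ccccc3)c(OC)c2)ccc1OCc1ccccc1
F3 | step 7 | (3R,4S,5R)-5-[4-(benzyloxy)-3-methoxyphenyl]-4-({[4-(benzyloxy)-3-methoxyphenyl]methoxy}methyl)-3-{[4-(benzyloxy)-3-methoxyphenyl](hydroxy)methyl}oxolan-3-ol (side-chain carbinol as a mixture) | COc1cc([C@@H]2OC[C@@](O)(C(O)c3ccc(OCc4ccccc4)c(OC)c3)[C@H]2COCc2ccc(OCc3ccccc3)c(OC)c2)ccc1OCc1ccccc1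
F0 | step 5 | none | none
F0 | step 9 | none | none
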